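The disconnection on which everything rests cuts ring C at the aryl–carbonyl bond C4–C4a. The cyclisation precursor is an (S)-3-aryl-3-aryloxypropanoic Weinreb amide in which ring A is a bis-MOM-protected 2-geranylphloroglucinol ether carrying one iodine ortho to the ether oxygen. The step exploits the symmetry of this ring A: before closure the two carbons flanking the O1-bearing carbon (C4a and C8) are equivalent, so one iodine suffices and no regiochemical question arises. Iodine–lithium exchange makes C4a a carbanion that attacks the amide carbonyl (Parham cyclisation), closing the pyranone ring under acid-free conditions that spare the geranyl chain, the acetals and the preset C2 stereocentre.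

Key step: step 9

Remark: the single stereocentre (C2) of the target reads as S and the side-chain alkene as E; flavanone numbering (O1, C2, C3, C4, C4a, C5 to C8, C8a; ring B primed) is used throughout.

Step 1
Reactants: 1 resorcinol
Product: 2 1,3-bis(methoxymethoxy)benzene
Conditions: NaH, MOMCl, DMF, 0 °C → rt
Reagents that add atoms: chloromethyl methyl ether, COCCl
Why: Williamson-type O-alkylation of the sodium bis-phenoxide gives the bis-acetal, which later directs the metalation.

Step 2
Reactants: 2 1,3-bis(methoxymethoxy)benzene; 3 geranyl bromide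
Product: 5 2-[(2E)-3,7-dimethylocta-2,6-dien-1-yl]-1,3-bis(methoxymethoxy)benzene, via 2-lithio-1,3-bis(methoxymethoxy)benzene 4 (not isolated)
Conditions: n-BuLi, THF, 0 °C → rt; CuI (10 mol %), then 3, −78 °C → rt
Reagents that add atoms: none
Why: Directed ortho-metalation takes the carbon between the two coordinating MOM ethers, and the copper-assisted aryl nucleophile displaces the primary allylic bromide at its alpha carbon, so the E alkene should be kept.

Step 3
Reactants: 5 2-[(2E)-3,7-dimethylocta-2,6-dien-1-yl]-1,3-bis(methoxymethoxy)benzene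
Product: 7 4-[(2E)-3,7-dimethylocta-2,6-dien-1-yl]-3,5-bis(methoxymethoxy)phenol, via arylboronic acid pinacol ester 6 (not isolated)
Conditions: [Ir(OMe)(cod)]2 (1.5 mol %), 4,4'-di-tert-butyl-2,2'-bipyridine (3 mol %), B2pin2 (1.0 equiv), THF, 60 °C; then 30% aq. H2O2, NaOH, THF/H2O, 0 °C
Reagents that add atoms: hydrogen peroxide, OO
Why: Sterically governed iridium-catalysed C–H borylation should take the only arene C–H without an ortho substituent (para to the geranyl group), and basic peroxide oxidation of the C–B bond gives the phenol without touching the unactivated trisubstituted alkenes.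

Step 4
Reactants: 7 4-[(2E)-3,7-dimethylocta-2,6-dien-1-yl]-3,5-bis(methoxymethoxy)phenol
Product: 8 4-[(2E)-3,7-dimethylocta-2,6-dien-1-yl]-2-iodo-3,5-bis(methoxymethoxy)phenol
Conditions: I2 (1.0 equiv), NaHCO3, THF/H2O, 0 °C
Reagents that add atoms: iodine, II
Why: Electrophilic aromatic iodination of the strongly activated phenoxide goes ortho to the hydroxyl group (para is blocked and the two ortho carbons are equivalent by symmetry), much faster than any reaction of iodine with the isolated alkenes.

Step 5
Reactants: 9 methyl 3-hydroxy-4-methoxybenzoate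
Product: 10 methyl 4-methoxy-3-(methoxymethoxy)benzoate
Conditions: NaH, MOMCl, DMF, 0 °C → rt
Reagents that add atoms: chloromethyl methyl ether, COCCl
Why: O-alkylation of the phenoxide masks the ring B phenol as the same acetal used on ring A, so that one final operation frees all three.

Step 6
Reactants: 10 methyl 4-methoxy-3-(methoxymethoxy)benzoate; 11 N-methoxy-N-methylacetamide
Product: 13 N-methoxy-3-[4-methoxy-3-(methoxymethoxy)phenyl]-N-methyl-3-oxopropanamide, via lithium enolate 12 (not isolated)
Conditions: LiN(i-Pr)2 (2.2 equiv), 11, THF, −78 °C; then 10, −78 → −20 °C; sat. aq. NH4Cl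
Reagents that add atoms: none
Why: Crossed Claisen condensation: the preformed amide enolate is acylated by the non-enolisable benzoate, and the beta-keto amide is shielded from further attack as its enolate until the quench.

Step 7
Reactants: 13 N-methoxy-3-[4-methoxy-3-(methoxymethoxy)phenyl]-N-methyl-3-oxopropanamide
Product: 14 (3R)-3-hydroxy-N-methoxy-3-[4-methoxy-3-(methoxymethoxy)phenyl]-N-methylpropanamide
Conditions: RuCl[(R,R)-TsDPEN](p-cymene) (1 mol %), HCO2H/Et3N (5:2), CH2Cl2, 30 °C
Reagents that add atoms: none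
Why: Noyori–Ikariya asymmetric transfer hydrogenation of the aryl ketone, in which the CH/π contact between the aryl group and the cymene ligand in the six-membered hydride-transfer transition state should make the (R,R)-catalyst deliver the R carbinol.

Step 8
Reactants: 8 4-[(2E)-3,7-dimethylocta-2,6-dien-1-yl]-2-iodo-3,5-bis(methoxymethoxy)phenol; 14 (3R)-3-hydroxy-N-methoxy-3-[4-methoxy-3-(methoxymethoxy)phenyl]-N-methylpropanamide
Product: 15 (3S)-3-{4-[(2E)-3,7-dimethylocta-2,6-dien-1-yl]-2-iodo-3,5-bis(methoxymethoxy)phenoxy}-N-methoxy-3-[4-methoxy-3-(methoxymethoxy)phenyl]-N-methylpropanamide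
Conditions: PPh3, DIAD, toluene, −20 °C → rt
Reagents that add atoms: none
Why: Mitsunobu etherification, in which the acidic ortho-iodophenol displaces the alkoxyphosphonium in an SN2 step with inversion (R carbinol to S ether), the non-polar solvent and low temperature being chosen to disfavour ionisation at the benzylic carbon.

Step 9
Reactants: 15 (3S)-3-{4-[(2E)-3,7-dimethylocta-2,6-dien-1-yl]-2-iodo-3,5-bis(methoxymethoxy)phenoxy}-N-methoxy-3-[4-methoxy-3-(methoxymethoxy)phenyl]-N-methylpropanamide
Product: 18 (2S)-6-[(2E)-3,7-dimethylocta-2,6-dien-1-yl]-2-[4-methoxy-3-(methoxymethoxy)phenyl]-5,7-bis(methoxymethoxy)chroman-4-one, via aryllithium 16 (not isolated), via lithium hemiaminal 17 (not isolated)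
Conditions: t-BuLi (2.1 equiv), THF/Et2O, −100 → −78 °C; then sat. aq. NH4Cl
Reagents that add atoms: none
Why: Iodine–lithium exchange with t-BuLi at −100 °C is faster than attack of the alkyllithium on the amide and gives aryllithium 16, whose C4a carbanion, flanked by two ortho oxygens, adds to the Weinreb carbonyl to give the N,O-chelated lithium hemiaminal 17, which collapses to the C4 ketone only on aqueous quench. This is a Parham cyclisation (intramolecular acylation of an aryllithium by a Weinreb amide), the known route from 2-haloaryl ethers of 3-hydroxy acid derivatives to chroman-4-ones. Ring C closes in 6-exo-trig mode by formation of the C4–C4a bond. No stereocentre is created: C2 is carried in from 15, and because the carbonyl stays masked in 17 until work-up, no enolate can expel the aryloxide (retro-oxa-Michael) and racemise it. The step needs exchange and ring closure to outrun deprotonation alpha to the amide with loss of the aryloxide, and this is secured by the iodide (fastest exchange), the low temperature, the second equivalent of t-BuLi that destroys tert-butyl iodide, and the lowered basicity of the doubly oxygen-flanked aryllithium. Regiochemistry is fixed by the iodine, and since C4a and C8 of the open precursor are equivalent, the product can only be the 6-geranyl isomer.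

Step 10
Reactants: 18 (2S)-6-[(2E)-3,7-dimethylocta-2,6-dien-1-yl]-2-[4-methoxy-3-(methoxymethoxy)phenyl]-5,7-bis(methoxymethoxy)chroman-4-one
Product: 19 (2S)-6-[(2E)-3,7-dimethylocta-2,6-dien-1-yl]-5,7-dihydroxy-2-(3-hydroxy-4-methoxyphenyl)chroman-4-one (CNP0264411.1)
Conditions: 3 M aq. HCl, MeOH, 45 °C, short reaction time
Reagents that add atoms: none
Why: Acid-catalysed acetal exchange with methanol removes the three MOM groups (the peri 5-O-MOM first); the time is kept short to limit acid-induced addition of the freed phenols to the geranyl alkene and ring-opening at C2.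

Compound list
1 | resorcinol | Oc1cccc(O)c1 | starting material
2 | 1,3-bis(methoxymethoxy)benzene | COCOc1cccc(OCOC)c1 | intermediate
3 | geranyl bromide, (2E)-1-bromo-3,7-dimethylocta-2,6-diene | BrC/C=C(\C)CCC=C(C)C | starting material
4 | 2-lithio-1,3-bis(methoxymethoxy)benzene | [Li]c1c(OCOC)cccc1OCOC | intermediate
5 | 2-[(2E)-3,7-dimethylocta-2,6-dien-1-yl]-1,3-bis(methoxymethoxy)benzene | COCOc1cccc(OCOC)c1C/C=C(\C)CCC=C(C)C | intermediate
6 | 2-{4-[(2E)-3,7-dimethylocta-2,6-dien-1-yl]-3,5-bis(methoxymethoxy)phenyl}-4,4,5,5-tetramethyl-1,3,2-dioxaborolane | COCOc1cc(B2OC(C)(C)C(C)(C)O2)cc(OCOC)c1C/C=C(\C)CCC=C(C)C | intermediate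
7 | 4-[(2E)-3,7-dimethylocta-2,6-dien-1-yl]-3,5-bis(methoxymethoxy)phenol | COCOc1cc(O)cc(OCOC)c1C/C=C(\C)CCC=C(C)C | intermediate
8 | 4-[(2E)-3,7-dimethylocta-2,6-dien-1-yl]-2-iodo-3,5-bis(methoxymethoxy)phenol | COCOc1cc(O)c(I)c(OCOC)c1C/C=C(\C)CCC=C(C)C | intermediate
9 | methyl 3-hydroxy-4-methoxybenzoate | COC(=O)c1ccc(OC)c(O)c1 | starting material
10 | methyl 4-methoxy-3-(methoxymethoxy)benzoate | COC(=O)c1ccc(OC)c(OCOC)c1 | intermediate
11 | N-methoxy-N-methylacetamide | CC(=O)N(C)OC | starting material
12 | lithium enolate of N-methoxy-N-methylacetamide | [Li]OC(=C)N(C)OC | intermediate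
13 | N-methoxy-3-[4-methoxy-3-(methoxymethoxy)phenyl]-N-methyl-3-oxopropanamide | COc1ccc(C(=O)CC(=O)N(C)OC)cc1OCOC | intermediate
14 | (3R)-3-hydroxy-N-methoxy-3-[4-methoxy-3-(methoxymethoxy)phenyl]-N-methylpropanamide | COc1ccc([C@@H](CC(=O)N(C)OC)O)cc1OCOC | intermediate
15 | (3S)-3-{4-[(2E)-3,7-dimethylocta-2,6-dien-1-yl]-2-iodo-3,5-bis(methoxymethoxy)phenoxy}-N-methoxy-3-[4-methoxy-3-(methoxymethoxy)phenyl]-N-methylpropanamide | COc1ccc([C@H](CC(=O)N(C)OC)Oc2cc(OCOC)c(C/C=C(\C)CCC=C(C)C)c(OCOC)c2I)cc1OCOC | intermediate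
16 | aryllithium from 15 (lithium in place of iodine at C4a) | COc1ccc([C@H](CC(=O)N(C)OC)Oc2cc(OCOC)c(C/C=C(\C)CCC=C(C)C)c(OCOC)c2[Li])cc1OCOC | intermediate
17 | lithium hemiaminal (C4 lithium alkoxide bearing the N-methoxy-N-methylamino group; C4 epimers, C2 S) | COc1ccc([C@@H]2CC(O[Li])(N(C)OC)c3c(cc(OCOC)c(C/C=C(\C)CCC=C(C)C)c3OCOC)O2)cc1OCOC | intermediate
18 | (2S)-6-[(2E)-3,7-dimethylocta-2,6-dien-1-yl]-2-[4-methoxy-3-(methoxymethoxy)phenyl]-5,7-bis(methoxymethoxy)chroman-4-one | COc1ccc([C@@H]2CC(=O)c3c(cc(OCOC)c(C/C=C(\C)CCC=C(C)C)c3OCOC)O2)cc1OCOC | intermediate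
19 | (2S)-6-[(2E)-3,7-dimethylocta-2,6-dien-1-yl]-5,7-dihydroxy-2-(3-hydroxy-4-methoxyphenyl)chroman-4-one (CNP0264411.1) | COc1ccc([C@@H]2CC(=O)c3c(cc(O)c(C/C=C(\C)CCC=C(C)C)c3O)O2)cc1O | target

Total step count: 10 steps.
Longest linear sequence: 7 steps (steps 1, 2, 3, 4, 8, 9, 10 from resorcinol); the ring B branch (steps 5, 6, 7) joins at step 8.

Steps most likely to fail

Step 8 (Mitsunobu etherification). The activated alcohol may ionise at the para-methoxy-substituted benzylic carbon, which would erode the enantiopurity, or it may be dehydrated to the cinnamoyl amide. The fallback forms the C2–O1 bond on a metal-bound allyl fragment instead; it sets out from phenol 8 (with purchased 3-hydroxy-4-methoxybenzaldehyde) and comes back at 15. The aldehyde is MOM-protected (NaH, MOMCl) to 4-methoxy-3-(methoxymethoxy)benzaldehyde F1, which Horner–Wadsworth–Emmons olefination (triethyl phosphonoacetate, NaH, THF) converts to ethyl (2E)-3-[4-methoxy-3-(methoxymethoxy)phenyl]prop-2-enoate F2. Reduction with i-Bu2AlH gives (2E)-3-[4-methoxy-3-(methoxymethoxy)phenyl]prop-2-en-1-ol F3, and methyl chloroformate/pyridine gives the cinnamyl methyl carbonate F4. Phenol 8 is deprotonated with NaH to the sodium phenoxide F5, which is allylated with F4 under [Ir(cod)Cl]2 and a chiral phosphoramidite ligand (branched-selective, enantioselective allylic etherification; the ligand enantiomer is chosen to give the S ether) to give the branched allyl aryl ether F6. Hydroboration of the terminal vinyl group with 9-BBN (selective over the trisubstituted alkenes) gives the B-alkyl-9-borabicyclononane F7, and NaBO3·4H2O oxidation gives the primary alcohol F8. Oxidation with TEMPO/PhI(OAc)2 in MeCN/H2O gives the carboxylic acid F9, and coupling with N,O-dimethylhydroxylamine hydrochloride (EDC, i-Pr2NEt) returns to 15.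

Step 9 (Parham cyclisation). The aryllithium may instead take a proton from the carbon alpha to the amide, after which the aryloxide is expelled, or the alkyllithium may attack the amide before the exchange. The fallback forms the same C4–C4a bond under non-basic conditions; it sets out from 15 and comes back at 18. Reduction of the Weinreb amide with i-Bu2AlH (THF, −78 °C) gives the 3-aryloxy-3-arylpropanal F10. An intramolecular Nozaki–Hiyama–Kishi reaction (CrCl2, NiCl2 cat., DMF, rt) adds the aryl iodide to the aldehyde and gives the flavan-4-ol F11 as a mixture of C4 epimers. Dess–Martin periodinane (NaHCO3, CH2Cl2) then oxidises F11 to 18.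

Step 3 (borylation in the presence of the geranyl chain). Iridium-catalysed hydroboration or isomerisation of the trisubstituted alkenes by pinacolborane may compete with arene C–H borylation. The fallback installs the oxygen before the alkenes; it sets out from 2 and comes back at 7. Compound 2 is borylated under the same iridium catalysis to the 3,5-bis(methoxymethoxy)phenylboronic acid pinacol ester F12 and oxidised (H2O2, NaOH) to 3,5-bis(methoxymethoxy)phenol F13. Silylation (i-Pr3SiCl, imidazole, DMF) gives the triisopropylsilyl ether F14, and n-BuLi deprotonates between the two MOM ethers (the bulky silyl ether does not direct) to give the aryllithium F15. Copper-catalysed alkylation with 3 gives the geranylated silyl ether F16, and Bu4NF in THF releases 7.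

Further compounds
F1 | step 8 | 4-methoxy-3-(methoxymethoxy)benzaldehyde | COCOc1cc(C=O)ccc1OC
F2 | step 8 | ethyl (2E)-3-[4-methoxy-3-(methoxymethoxy)phenyl]prop-2-enoate | CCOC(=O)/C=C/c1ccc(OC)c(OCOC)c1
F3 | step 8 | (2E)-3-[4-methoxy-3-(methoxymethoxy)phenyl]prop-2-en-1-ol | OC/C=C/c1ccc(OC)c(OCOC)c1
F4 | step 8 | (2E)-3-[4-methoxy-3-(methoxymethoxy)phenyl]prop-2-en-1-yl methyl carbonate | COC(=O)OC/C=C/c1ccc(OC)c(OCOC)c1
F5 | step 8 | sodium 4-[(2E)-3,7-dimethylocta-2,6-dien-1-yl]-2-iodo-3,5-bis(methoxymethoxy)phenoxide | [Na+].[O-]c1cc(OCOC)c(C/C=C(\C)CCC=C(C)C)c(OCOC)c1I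
F6 | step 8 | (S)-branched allyl aryl ether, 1-aryl-1-aryloxyprop-2-ene | COc1ccc([C@H](C=C)Oc2cc(OCOC)c(C/C=C(\C)CCC=C(C)C)c(OCOC)c2I)cc1OCOC
F7 | step 8 | B-alkyl-9-borabicyclo[3.3.1]nonane from F6 | COc1ccc([C@H](CCB2C3CCCC2CCC3)Oc2cc(OCOC)c(C/C=C(\C)CCC=C(C)C)c(OCOC)c2I)cc1OCOC
F8 | step 8 | (3S)-3-aryloxy-3-arylpropan-1-ol | COc1ccc([C@H](CCO)Oc2cc(OCOC)c(C/C=C(\C)CCC=C(C)C)c(OCOC)c2I)cc1OCOC
F9 | step 8 | (3S)-3-aryloxy-3-arylpropanoic acid | COc1ccc([C@H](CC(=O)O)Oc2cc(OCOC)c(C/C=C(\C)CCC=C(C)C)c(OCOC)c2I)cc1OCOC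
F10 | step 9 | (3S)-3-aryloxy-3-arylpropanal | COc1ccc([C@H](CC=O)Oc2cc(OCOC)c(C/C=C(\C)CCC=C(C)C)c(OCOC)c2I)cc1OCOC
F11 | step 9 | (2S)-tris-MOM-protected 6-geranylflavan-4-ol (C4 epimers) | COc1ccc([C@@H]2CC(O)c3c(cc(OCOC)c(C/C=C(\C)CCC=C(C)C)c3OCOC)O2)cc1OCOC
F12 | step 3 | 2-[3,5-bis(methoxymethoxy)phenyl]-4,4,5,5-tetramethyl-1,3,2-dioxaborolane | COCOc1cc(OCOC)cc(B2OC(C)(C)C(C)(C)O2)c1
F13 | step 3 | 3,5-bis(methoxymethoxy)phenol | COCOc1cc(O)cc(OCOC)c1
F14 | step 3 | [3,5-bis(methoxymethoxy)phenoxy]triisopropylsilane | COCOc1cc(O[Si](C(C)C)(C(C)C)C(C)C)cc(OCOC)c1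
F15 | step 3 | 2-lithio derivative of F14 (lithium between the two MOM ethers) | [Li]c1c(OCOC)cc(O[Si](C(C)C)(C(C)C)C(C)C)cc1OCOC
F16 | step 3 | {4-[(2E)-3,7-dimethylocta-2,6-dien-1-yl]-3,5-bis(methoxymethoxy)phenoxy}triisopropylsilane | COCOc1cc(O[Si](C(C)C)(C(C)C)C(C)C)cc(OCOC)c1C/C=C(\C)CCC=C(C)C
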